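**Retrosynthetic overview**
- The dihydropyran ring is opened by a retro-hetero-Diels–Alder reaction across O–C4 and CH2–C5. This gives (−)-β-caryophyllene and an α-methylene trione (ortho-quinone methide).
- The quinone methide is cut at the C4'–CH2 bond into a polarity-reversed trione (an enolonium equivalent, the phenyliodonium zwitterion) and a hydroxymethyl carbanion equivalent, (tributylstannyl)methanol.
- The zwitterion comes from isobutyrylfilicinic acid and PhI(OAc)2.
- Isobutyrylfilicinic acid comes from dearomatising gem-dimethylation of isobutyrylphloroglucinol, itself from phloroglucinol and isobutyryl chloride.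
- Ring order: the six-membered carbocycle is the bought arene (dearomatised in step 2); the four- and nine-membered rings arrive intact with caryophyllene; the dihydropyran is formed last.

Assumption: C1–C15 refer to the caryophyllane part (C1/C9 ring fusion, C4 methyl-bearing, C5 its alkene partner, C8 exocyclic methylene) and C1'–C6' to the trione ring (C2' acyl-bearing, C4' the free CH, C6' gem-dimethyl); on this basis the target is (1R,4S,5R,9S).

**Step 1**
Reactants: 1 phloroglucinol (benzene-1,3,5-triol); 2 isobutyryl chloride (2-methylpropanoyl chloride)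
Product: 3 2-methyl-1-(2,4,6-trihydroxyphenyl)propan-1-one
Conditions: AlCl3 (4 equiv), PhNO2, 65 °C; aq. HCl work-up
Reagents that add atoms: none
Why: Friedel–Crafts acylation of the strongly activated arene stops at monoacylation because the chelated aryl ketone is deactivated; no stereocentre is formed.

**Step 2**
Reactants: 3 2-methyl-1-(2,4,6-trihydroxyphenyl)propan-1-one
Product: 4 3,5-dihydroxy-6,6-dimethyl-2-(2-methylpropanoyl)cyclohexa-2,4-dien-1-one (isobutyrylfilicinic acid)
Conditions: NaOMe (3 equiv), MeI (2.1 equiv), MeOH, 0 °C to rt; aq. HCl
Reagents that add atoms: iodomethane, CI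
Why: Base-mediated C-methylation of the phloroglucinol polyanion (dearomatising gem-dimethylation) puts the second methyl on the already methylated, most nucleophilic ring carbon, giving the non-aromatisable dienone, while two equivalents of MeI limit over-methylation; no stereocentre is formed.

**Step 3**
Reactants: 4 isobutyrylfilicinic acid
Product: 5 phenyliodonium zwitterion of 4 (3-hydroxy-6,6-dimethyl-2-(2-methylpropanoyl)-4-(phenyl-λ3-iodanylidene)cyclohex-2-ene-1,5-dione)
Conditions: PhI(OAc)2 (1.05 equiv), KOH (2 equiv), MeOH, −10 to 0 °C
Reagents that add atoms: (diacetoxyiodo)benzene, CC(=O)OI(OC(C)=O)c1ccccc1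
Why: Iodonium ylide formation (ligand exchange of the acidic 1,3-dione on trivalent iodine, then loss of acetate) occurs at C4', the only ring carbon bearing hydrogen, and turns this normally nucleophilic carbon into an electrophilic enolonium equivalent; no stereocentre is formed.

**Step 4**
Reactants: 5 phenyliodonium zwitterion of 4; 6 (−)-β-caryophyllene ((1R,4E,9S)-4,11,11-trimethyl-8-methylidenebicyclo[7.2.0]undec-4-ene)
Product: 9 target (1R,4S,5R,9S)-caryophyllene–isobutyrylfilicinic acid adduct, via stannyl hydroxymethyl enolate 7 (not isolated), via ortho-quinone methide 8 (not isolated)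
Conditions: Bu3SnCH2OH (1.2 equiv), Pd2(dba)3 (2.5 mol%), AsPh3 (10 mol%), dioxane, 25–50 °C; then 6 (4 equiv), 95 °C; HPLC separation from the C4/C5 diastereomer
Reagents that add atoms: (tributylstannyl)methanol, OC[Sn](CCCC)(CCCC)CCCC
Why: Proposed new method: zerovalent palladium inserts into the C4'–I bond of the enolonium equivalent 5 with loss of PhI, the stannane hands over its CH2OH group as a carbanion equivalent (Stille-type transmetalation, then reductive elimination) so that the C4'–CH2 bond is made with the trione carbon as the electrophile (7), E1cB loss of tributyltin hydroxide gives quinone methide 8, and 8 adds as a heterodiene (oxygen of the C5' carbonyl to C4, CH2 to C5) suprafacially across the strained (E)-C4=C5 bond of 6 in an inverse-electron-demand hetero-Diels–Alder reaction, so that the E geometry fixes the trans C4/C5 ring fusion, C1/C9 of 6 are untouched, and attack on the alkene face opposite to the one epoxidised in natural caryophyllene oxide (the face open in the ββ conformer) gives 4S,5R; the closest known reaction types are the palladium-catalysed Suzuki-type arylation of phenyliodonium zwitterions of cyclic 1,3-diones, the Stille hydroxymethylation of aryl halides with this stannane, and the quinone-methide hetero-Diels–Alder route to caryophyllene meroterpenoids.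

**Compound list**
1 | phloroglucinol (benzene-1,3,5-triol) | Oc1cc(O)cc(O)c1 | starting material
2 | isobutyryl chloride (2-methylpropanoyl chloride) | CC(C)C(Cl)=O | starting material
3 | 2-methyl-1-(2,4,6-trihydroxyphenyl)propan-1-one | CC(C)C(=O)c1c(O)cc(O)cc1O | intermediate
4 | 3,5-dihydroxy-6,6-dimethyl-2-(2-methylpropanoyl)cyclohexa-2,4-dien-1-one (isobutyrylfilicinic acid) | CC(C)C(=O)C1=C(O)C=C(O)C(C)(C)C1=O | intermediate
5 | phenyliodonium zwitterion of 4: 3-hydroxy-6,6-dimethyl-2-(2-methylpropanoyl)-4-(phenyl-λ3-iodanylidene)cyclohex-2-ene-1,5-dione | CC(C)C(=O)C1=C(O)[C-]([I+]c2ccccc2)C(=O)C(C)(C)C1=O | intermediate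
6 | (−)-β-caryophyllene, (1R,4E,9S)-4,11,11-trimethyl-8-methylidenebicyclo[7.2.0]undec-4-ene | C=C1CC/C=C(C)/CC[C@@H]2[C@@H]1CC2(C)C | starting material
7 | tributylstannyl enolate (tin on O5') of 3,5-dihydroxy-4-(hydroxymethyl)-6,6-dimethyl-2-(2-methylpropanoyl)cyclohexa-2,4-dien-1-one, formed in the flask | CC(C)C(=O)C1=C(O)C(CO)=C(O[Sn](CCCC)(CCCC)CCCC)C(C)(C)C1=O | intermediate
8 | ortho-quinone methide: 3-hydroxy-6,6-dimethyl-4-methylidene-2-(2-methylpropanoyl)cyclohex-2-ene-1,5-dione, formed in the flask | C=C1C(=O)C(C)(C)C(=O)C(C(=O)C(C)C)=C1O | intermediate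
9 | (1R,4S,5R,9S)-adduct (caryophyllane locants): dihydropyran trans-fused across C4 (O, CH3) and C5 (H, CH2), joined to the enolised 3-hydroxy-6,6-dimethyl-2-(2-methylpropanoyl)cyclohexenone ring; C8 exocyclic methylene and trans-fused gem-dimethylcyclobutane retained | C=C1CC[C@@H]2CC3=C(O[C@@]2(C)CC[C@@H]2[C@@H]1CC2(C)C)C(C)(C)C(=O)C(C(=O)C(C)C)=C3O | target

**Step count and risks**
Total step count: 4. Longest linear sequence: 4 steps (1 → 3 → 4 → 5 → 9); 6 enters in the last step.

The step most likely to fail is step 4, for two reasons.
- Transfer of an sp3 carbon to the palladium enolate from 5 is untested for an acidic acyl trione. Protodepalladation back to 4 (which would trap 8 as a methylene-bis adduct) and ylide decomposition compete.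
- The cycloaddition gives two trans-fused diastereomers. The target is the adduct on the face opposite to the one epoxidised in natural caryophyllene oxide, so I expect it to be the minor one (roughly 1:2.5, by analogy with reported caryophyllene quinone-methide cycloadditions), and separation is unavoidable.

The fallback sets out from 5 and comes back at 8. Suzuki-type methylation of 5 with methylboronic acid (Pd2(dba)3, P(t-Bu)3, K3PO4, dioxane/water, rt) gives norflavesone F1. F1 is then dehydrogenated in the presence of 6 with TEMPO and Ag2O in toluene at 60 °C, so that 8 is made oxidatively from a C-methyl group instead of by elimination, and continues to 9.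

Second is step 3: the hypervalent ylide of an acyl trione may over-oxidise or rearrange on storage. The fallback sets out from 4 and comes back at 8. Iodination of 4 at C4' with N-iodosuccinimide (MeCN, 0 °C) gives the α-iodo trione F2, an enolonium equivalent based on monovalent iodine. Stille hydroxymethylation of F2 (Bu3SnCH2OH, Pd2(dba)3, AsPh3, CuI, dioxane, 60 °C) gives the hydroxymethyl trione F3, which loses water to 8 on heating with 6.

Third is step 2: methylation gives mixtures (mono-, 3,5-di-, tri- and O-methylated products) because the second ring CH stays nucleophilic. The fallback sets out from 3 and comes back at 8. Mono-iodination of 3 (N-iodosuccinimide, 1 equiv, MeCN, −20 °C) gives 1-(3-iodo-2,4,6-trihydroxyphenyl)-2-methylpropan-1-one F4, in which the second ring carbon is blocked by the iodine that is needed later. Gem-dimethylation of F4 (NaOMe, MeI, MeOH) can then take place only at the remaining CH and gives the α-iodo trione F2 directly, which goes on through the hydroxymethyl trione F3 to 8 as above.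

**Further compounds**
F1 | step 4 | norflavesone, 3,5-dihydroxy-4,6,6-trimethyl-2-(2-methylpropanoyl)cyclohexa-2,4-dien-1-one | CC(C)C(=O)C1=C(O)C(C)=C(O)C(C)(C)C1=O
F2 | step 3 | 3,5-dihydroxy-4-iodo-6,6-dimethyl-2-(2-methylpropanoyl)cyclohexa-2,4-dien-1-one | CC(C)C(=O)C1=C(O)C(I)=C(O)C(C)(C)C1=O
F3 | step 3 | 3,5-dihydroxy-4-(hydroxymethyl)-6,6-dimethyl-2-(2-methylpropanoyl)cyclohexa-2,4-dien-1-one | CC(C)C(=O)C1=C(O)C(CO)=C(O)C(C)(C)C1=O
F4 | step 2 | 1-(3-iodo-2,4,6-trihydroxyphenyl)-2-methylpropan-1-one | CC(C)C(=O)c1c(O)cc(O)c(I)c1O
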